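**Retrosynthetic overview**
1. Target 27 ⇐ desilylation, C10 tigloylation, convex-face reduction at C10, C6 aroylation, exo-to-endo alkene shift and chelation-controlled C6 reduction ⇐ 8-methylidene cis-hydroazulene-6,10-dione 16.
2. 16 ⇐ de Mayo reaction of the cis-diquinane 1,3-dione 13 with allene: the five-membered ring B (C1, C5, C6, C9, C10) takes up two allene carbons and becomes the seven-membered ring (C1, C5, C6, C7, C8, C9, C10).
3. Enabling feature: in the seven-membered ring the oxygen-bearing C6 and C10 flank the ring-fusion bond C1–C5 (a cycloheptane-1,4-dione, the retro-aldol product of a cyclobutanol fused to a cyclopentane-1,3-dione), and C7–C8(=C14)–C9 is a symmetric three-carbon bridge, so both enol tautomers and all photoadduct isomers converge; the cis fusion is inherited from the diquinane.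
4. 13 ⇐ β-oxidation of ring B in diquinane ketol 9 ⇐ copper-catalysed asymmetric conjugate methylation/intramolecular aldol of enone ketone 7 (sets C1, C5, C4 and closes ring A) ⇐ 3-ethoxycyclopent-2-en-1-one + homoprenyl Grignard reagent.
5. Ring order: ring B (purchased cyclopentenone) → ring A (step 4) → ring B expanded to the seven-membered ring (step 8).

Key step: step 8

Remark: daucane numbering is used in the discussion (C1 angular C–CH3, C4 carbinol carbon with the isopropyl group, C5 ring-fusion CH, C6 aroyloxy carbon, C8 vinylic C–CH3, C10 tigloyloxy carbon, C14 the carbon on C8); the given descriptors mean a cis-fused bicycle (C1–CH3 and C5–H syn) with the C4, C6 and C10 oxygens all on the opposite, concave face, and an (E)-2-methylbut-2-enoate (tiglate).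

**Step 1**
Reactants: 1 3-ethoxycyclopent-2-en-1-one; 2 5-bromo-2-methylpent-2-ene
Product: 5 3-(4-methylpent-3-en-1-yl)cyclopent-2-en-1-one, via Grignard reagent 3 (not isolated), via magnesium alkoxide adduct 4 (not isolated)
Conditions: 2, Mg, THF, rt; add 1, 0 °C; then 1 M HCl, rt
Reagents that add atoms: none
Why: Stork–Danheiser enone synthesis: the Grignard reagent adds 1,2 to the vinylogous ester, and acidic hydrolysis of the enol ether with loss of water transposes the carbonyl to give the 3-alkyl enone without forming a stereocentre.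

**Step 2**
Reactants: 5 3-(4-methylpent-3-en-1-yl)cyclopent-2-en-1-one
Product: 6 3-[2-(3,3-dimethyloxiran-2-yl)ethyl]cyclopent-2-en-1-one (racemic)
Conditions: mCPBA, NaHCO3, CH2Cl2, 0 °C
Reagents that add atoms: 3-chloroperoxybenzoic acid, OOC(=O)c1cccc(Cl)c1
Why: Prilezhaev epoxidation is chemoselective for the electron-rich trisubstituted alkene over the electron-poor enone, and the racemic epoxide stereocentre is erased in step 3.

**Step 3**
Reactants: 6 3-[2-(3,3-dimethyloxiran-2-yl)ethyl]cyclopent-2-en-1-one
Product: 7 3-(4-methyl-3-oxopentyl)cyclopent-2-en-1-one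
Conditions: BF3·OEt2 (0.3 equiv), CH2Cl2, −40 → 0 °C
Reagents that add atoms: none
Why: Meinwald rearrangement: the Lewis acid opens the epoxide at its tertiary carbon and a 1,2-hydride shift from the neighbouring carbon gives the isopropyl ketone, the oxygen staying on the future C4.

**Step 4**
Reactants: 7 3-(4-methyl-3-oxopentyl)cyclopent-2-en-1-one
Product: 9 diquinane ketol (3aS,6R,6aR)-6-hydroxy-3a-methyl-6-(propan-2-yl)hexahydropentalen-1(2H)-one, via dimethylaluminium enolate 8 (not isolated)
Conditions: Me3Al (1.5 equiv), Cu(O2CC4H3S) (copper thiophene-2-carboxylate, 5 mol %), Ph2P–N[CH(CH3)Ph]2 (SimplePhos ligand, single enantiomer, 10 mol %), Et2O, −30 → 0 °C; aq. HCl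
Reagents that add atoms: trimethylaluminium, C[Al](C)C
Why: Copper-catalysed asymmetric conjugate addition of Me3Al to the 3-alkylcyclopentenone sets the quaternary C1 under ligand control (the ligand antipode is chosen that gives the 3aS centre), and the regiodefined C5 aluminium enolate then closes ring A by intramolecular aldol addition to the side-chain ketone (conjugate addition–aldol cyclisation), the bicyclo[3.3.0] geometry enforcing the cis fusion at C5 and the aluminium-bridged closed transition state placing the C4 oxygen syn to C6 with the isopropyl group on the convex face.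

**Step 5**
Reactants: 9 diquinane ketol
Product: 10 (3aS,6R,6aR)-6-hydroxy-3a-methyl-6-(propan-2-yl)-4,5,6,6a-tetrahydropentalen-1(3aH)-one
Conditions: IBX (2.2 equiv), 4-methoxypyridine N-oxide (2.2 equiv), DMSO, 25 °C
Reagents that add atoms: none
Why: IBX-mediated ketone dehydrogenation can only introduce the C9=C10 double bond because the other α-carbon C5 has no β-hydrogen (C1 and C4 are quaternary), and the tertiary alcohol is inert to IBX.

**Step 6**
Reactants: 10 diquinane enone
Product: 12 (3R,3aR,6R,6aR)-3,6-dihydroxy-3a-methyl-6-(propan-2-yl)hexahydropentalen-1(2H)-one, via boryl ketone 11 (not isolated)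
Conditions: B2pin2 (1.1 equiv), CuCl (5 mol %), Xantphos (5 mol %), NaOtBu (10 mol %), MeOH (2 equiv), THF, rt; then NaBO3·4H2O, THF/H2O, rt
Reagents that add atoms: sodium perborate (written as its NaBO3 unit), [Na+].[O-]OB=O
Why: Copper-catalysed conjugate borylation of the enone followed by stereoretentive C–B oxidation gives the β-hydroxy ketone under nearly neutral conditions that spare the tertiary aldol unit; boron should enter C10 from the convex face, but this stereocentre is erased in step 7.

**Step 7**
Reactants: 12 diquinane dihydroxy ketone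
Product: 13 diquinane dione (3aR,6R,6aR)-6-hydroxy-3a-methyl-6-(propan-2-yl)tetrahydropentalene-1,3(2H,3aH)-dione
Conditions: IBX (1.5 equiv), DMSO, rt
Reagents that add atoms: none
Why: IBX oxidises the secondary β-hydroxy ketone to the 1,3-diketone without over-oxidation at C9 and leaves the tertiary C4 alcohol untouched.

**Step 8**
Reactants: 13 diquinane dione; 14 propadiene (allene)
Product: 16 (3R,3aR,8aR)-3-hydroxy-8a-methyl-6-methylidene-3-(propan-2-yl)-2,3,3a,6,7,8a-hexahydroazulene-4,8(1H,5H)-dione, via cyclobutanol photoadduct 15 (not isolated)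
Conditions: 14 (excess, condensed), hν (254 nm, quartz), MeCN, −40 °C; then rt
Reagents that add atoms: none
Why: De Mayo reaction: light excites the enol of the ring B 1,3-dione, which adds across one C=C of allene in a stepwise [2+2] photocycloaddition through a 1,4-biradical to give cyclobutanol 15, and the strained β-hydroxy ketone then undergoes spontaneous retro-aldol cleavage of the former ring B bond between C9 and the carbinol carbon, so that ring B becomes the seven-membered ring with both ketones (C6, C10) restored. The closest known reactions are the de Mayo ring expansion of cyclopentane-1,3-dione enols to cycloheptane-1,4-diones and the head-to-head photocycloaddition of allene to cyclic enones. The only ring closed is the cyclobutane, by intermolecular [2+2] photocycloaddition, whereas the seven-membered ring is not closed but arises by two-carbon expansion of ring B driven by release of cyclobutane strain. No new stereocentre remains in 16 because the cyclobutane centres are destroyed on fragmentation, while C1, C4 and C5 are untouched, so the cis fusion is carried over from the diquinane provided the work-up stays neutral and cold (C5–H is now α to the C6 ketone). The step needs head-to-head regioselectivity (central allene carbon to C9, the α-carbon of the enone chromophore), which the polarity of the excited enone should secure as in allene–cycloalkenone additions, and it needs no control of enol tautomer or π-face because the C7–C8(=CH2)–C9 bridge is symmetric and all adducts converge on 16. Irradiation at 254 nm addresses the strongly absorbing enol and not the weakly absorbing β,γ-unsaturated ketones of the product.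

**Step 9**
Reactants: 16 methylidene hydroazulenedione
Product: 18 (3R,3aS,4R,8aR)-3,4-dihydroxy-8a-methyl-6-methylidene-3-(propan-2-yl)-2,3,3a,4,5,6,7,8a-octahydroazulen-8(1H)-one, via diethylborinate chelate 17 (not isolated)
Conditions: Et2BOMe (1.1 equiv), THF/MeOH (4:1), −78 °C; NaBH4 (1.1 equiv), −78 °C; AcOH; MeOH co-evaporation
Reagents that add atoms: none
Why: Narasaka–Prasad reduction: the boron chelate between the C4 hydroxyl and the C6 carbonyl activates only this ketone and fixes its conformation so that external hydride attacks from the face syn to H5 (anti to C1), giving the 4,6-syn diol with the C6 oxygen on the concave face, while the unchelated neopentyl C10 ketone should survive at −78 °C.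

**Step 10**
Reactants: 18 keto diol
Product: 19 (3R,3aS,4R,8aR)-3,4-dihydroxy-6,8a-dimethyl-3-(propan-2-yl)-2,3,3a,4,5,8a-hexahydroazulen-8(1H)-one
Conditions: DBU (0.2 equiv), CH2Cl2, rt
Reagents that add atoms: none
Why: Base-catalysed isomerisation of the β,γ-unsaturated ketone through the C9 dienolate and protonation at the exocyclic carbon moves the double bond into conjugation with the only remaining ketone (C10), creating the C8=C9 alkene and the C8 methyl group regioselectively.

**Step 11**
Reactants: 20 4-hydroxybenzoic acid
Product: 22 4-[(tert-butyldimethylsilyl)oxy]benzoic acid, via silyl ester 21 (not isolated)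
Conditions: TBSCl (2.2 equiv), imidazole, DMF, rt; then AcOH/THF/H2O, rt
Reagents that add atoms: tert-butyldimethylsilyl chloride, CC(C)(C)[Si](C)(C)Cl
Why: Silylation of both the phenol and the acid followed by selective hydrolysis of the labile silyl ester gives the phenol-protected acid (silyl ether protection).

**Step 12**
Reactants: 19 enone diol; 22 4-[(tert-butyldimethylsilyl)oxy]benzoic acid
Product: 23 (3R,3aS,4R,8aR)-3-hydroxy-6,8a-dimethyl-8-oxo-3-(propan-2-yl)-1,2,3,3a,4,5,8,8a-octahydroazulen-4-yl 4-[(tert-butyldimethylsilyl)oxy]benzoate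
Conditions: DCC, DMAP, CH2Cl2, rt
Reagents that add atoms: none
Why: Steglich esterification acylates the secondary C6 hydroxyl with retention (the C–O bond is not broken), the tertiary C4 hydroxyl being unreactive.

**Step 13**
Reactants: 23 enone ester
Product: 24 (3R,3aS,4R,8S,8aR)-3,8-dihydroxy-6,8a-dimethyl-3-(propan-2-yl)-1,2,3,3a,4,5,8,8a-octahydroazulen-4-yl 4-[(tert-butyldimethylsilyl)oxy]benzoate
Conditions: NaBH4, CeCl3·7H2O, MeOH, −78 °C
Reagents that add atoms: none
Why: Luche reduction gives 1,2-reduction of the enone, and hydride is expected to attack C10 from the convex face of the cis-fused bicycle (the concave face is screened by ring A and by the C4 and C6 oxygen substituents), placing the new hydroxyl on the concave face, anti to the C1 methyl group.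

**Step 14**
Reactants: 24 allylic alcohol; 25 (2E)-2-methylbut-2-enoyl chloride (tigloyl chloride)
Product: 26 (3R,3aS,4R,8S,8aR)-3-hydroxy-6,8a-dimethyl-8-{[(2E)-2-methylbut-2-enoyl]oxy}-3-(propan-2-yl)-1,2,3,3a,4,5,8,8a-octahydroazulen-4-yl 4-[(tert-butyldimethylsilyl)oxy]benzoate
Conditions: pyridine, DMAP (cat.), CH2Cl2, 0 °C → rt
Reagents that add atoms: none
Why: DMAP-catalysed acylation with the acid chloride esterifies the secondary allylic C10 hydroxyl with retention, the weak base pyridine avoiding vinylketene formation and deconjugation of the tigloyl unit, and the tertiary hydroxyl does not react.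

**Step 15**
Reactants: 26 silyl-protected diester
Product: 27 (3R,3aS,4R,8S,8aR)-3-hydroxy-6,8a-dimethyl-8-{[(2E)-2-methylbut-2-enoyl]oxy}-3-(propan-2-yl)-1,2,3,3a,4,5,8,8a-octahydroazulen-4-yl 4-hydroxybenzoate
Conditions: TBAF, AcOH, THF, 0 °C
Reagents that add atoms: none
Why: Fluoride-mediated desilylation cleaves the aryl silyl ether, and buffering with acetic acid keeps the phenoxide from attacking the two esters, so no stereocentre is touched.

**Compound list**
1 | 3-ethoxycyclopent-2-en-1-one | CCOC1=CC(=O)CC1 | starting material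
2 | 5-bromo-2-methylpent-2-ene | CC(C)=CCCBr | starting material
3 | (4-methylpent-3-en-1-yl)magnesium bromide (not isolated) | CC(C)=CCC[Mg]Br | intermediate
4 | bromomagnesium 3-ethoxy-1-(4-methylpent-3-en-1-yl)cyclopent-2-en-1-olate (not isolated) | CCOC1=CC(CCC=C(C)C)(O[Mg]Br)CC1 | intermediate
5 | 3-(4-methylpent-3-en-1-yl)cyclopent-2-en-1-one | CC(C)=CCCC1=CC(=O)CC1 | intermediate
6 | 3-[2-(3,3-dimethyloxiran-2-yl)ethyl]cyclopent-2-en-1-one (racemic) | CC1(C)OC1CCC2=CC(=O)CC2 | intermediate
7 | 3-(4-methyl-3-oxopentyl)cyclopent-2-en-1-one | CC(C)C(=O)CCC1=CC(=O)CC1 | intermediate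
8 | dimethylaluminium C5 enolate of 3-methyl-3-(4-methyl-3-oxopentyl)cyclopentan-1-one, quaternary centre as in 9 (not isolated) | C[Al](C)OC1=C[C@@](C)(CCC(=O)C(C)C)CC1 | intermediate
9 | (3aS,6R,6aR)-6-hydroxy-3a-methyl-6-(propan-2-yl)hexahydropentalen-1(2H)-one | C1CC(=O)[C@@H]2[C@@]1(C)CC[C@@]2(O)C(C)C | intermediate
10 | (3aS,6R,6aR)-6-hydroxy-3a-methyl-6-(propan-2-yl)-4,5,6,6a-tetrahydropentalen-1(3aH)-one | C1=CC(=O)[C@@H]2[C@@]1(C)CC[C@@]2(O)C(C)C | intermediate
11 | 3-(pinacolatoboryl) derivative of 9, boron on the convex face (not isolated) | CC1(C)OB(OC1(C)C)[C@@H]3CC(=O)[C@@H]2[C@@]3(C)CC[C@@]2(O)C(C)C | intermediate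
12 | (3R,3aR,6R,6aR)-3,6-dihydroxy-3a-methyl-6-(propan-2-yl)hexahydropentalen-1(2H)-one | O[C@@H]1CC(=O)[C@@H]2[C@@]1(C)CC[C@@]2(O)C(C)C | intermediate
13 | (3aR,6R,6aR)-6-hydroxy-3a-methyl-6-(propan-2-yl)tetrahydropentalene-1,3(2H,3aH)-dione | O=C1CC(=O)[C@@H]2[C@@]1(C)CC[C@@]2(O)C(C)C | intermediate
14 | propadiene (allene) | C=C=C | starting material
15 | tricyclic methylidene cyclobutanol photoadduct, mixture of isomers at the cyclobutane carbons, one constitution written (not isolated) | O=C1C2C(=C)CC2(O)[C@@H]3[C@@]1(C)CC[C@@]3(O)C(C)C | intermediate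
16 | (3R,3aR,8aR)-3-hydroxy-8a-methyl-6-methylidene-3-(propan-2-yl)-2,3,3a,6,7,8a-hexahydroazulene-4,8(1H,5H)-dione | O=C1CC(=C)CC(=O)[C@@H]2[C@@]1(C)CC[C@@]2(O)C(C)C | intermediate
17 | O-diethylboranyl derivative of 16 at the tertiary oxygen, boron chelated to the C6 carbonyl (not isolated) | O=C1CC(=C)CC(=O)[C@@H]2[C@@]1(C)CC[C@@]2(OB(CC)CC)C(C)C | intermediate
18 | (3R,3aS,4R,8aR)-3,4-dihydroxy-8a-methyl-6-methylidene-3-(propan-2-yl)-2,3,3a,4,5,6,7,8a-octahydroazulen-8(1H)-one | O=C1CC(=C)C[C@@H](O)[C@@H]2[C@@]1(C)CC[C@@]2(O)C(C)C | intermediate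
19 | (3R,3aS,4R,8aR)-3,4-dihydroxy-6,8a-dimethyl-3-(propan-2-yl)-2,3,3a,4,5,8a-hexahydroazulen-8(1H)-one | O=C1C=C(C)C[C@@H](O)[C@@H]2[C@@]1(C)CC[C@@]2(O)C(C)C | intermediate
20 | 4-hydroxybenzoic acid | OC(=O)c1ccc(O)cc1 | starting material
21 | tert-butyldimethylsilyl 4-[(tert-butyldimethylsilyl)oxy]benzoate (not isolated) | CC(C)(C)[Si](C)(C)OC(=O)c1ccc(O[Si](C)(C)C(C)(C)C)cc1 | intermediate
22 | 4-[(tert-butyldimethylsilyl)oxy]benzoic acid | CC(C)(C)[Si](C)(C)Oc1ccc(cc1)C(O)=O | intermediate
23 | (3R,3aS,4R,8aR)-3-hydroxy-6,8a-dimethyl-8-oxo-3-(propan-2-yl)-1,2,3,3a,4,5,8,8a-octahydroazulen-4-yl 4-[(tert-butyldimethylsilyl)oxy]benzoate | O=C1C=C(C)C[C@@H](OC(=O)c2ccc(O[Si](C)(C)C(C)(C)C)cc2)[C@@H]3[C@@]1(C)CC[C@@]3(O)C(C)C | intermediate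
24 | (3R,3aS,4R,8S,8aR)-3,8-dihydroxy-6,8a-dimethyl-3-(propan-2-yl)-1,2,3,3a,4,5,8,8a-octahydroazulen-4-yl 4-[(tert-butyldimethylsilyl)oxy]benzoate | O[C@H]1C=C(C)C[C@@H](OC(=O)c2ccc(O[Si](C)(C)C(C)(C)C)cc2)[C@@H]3[C@@]1(C)CC[C@@]3(O)C(C)C | intermediate
25 | (2E)-2-methylbut-2-enoyl chloride (tigloyl chloride) | C/C=C(\C)C(Cl)=O | starting material
26 | (3R,3aS,4R,8S,8aR)-3-hydroxy-6,8a-dimethyl-8-{[(2E)-2-methylbut-2-enoyl]oxy}-3-(propan-2-yl)-1,2,3,3a,4,5,8,8a-octahydroazulen-4-yl 4-[(tert-butyldimethylsilyl)oxy]benzoate | C/C=C(\C)C(=O)O[C@H]1C=C(C)C[C@@H](OC(=O)c2ccc(O[Si](C)(C)C(C)(C)C)cc2)[C@@H]3[C@@]1(C)CC[C@@]3(O)C(C)C | intermediate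
27 | (3R,3aS,4R,8S,8aR)-3-hydroxy-6,8a-dimethyl-8-{[(2E)-2-methylbut-2-enoyl]oxy}-3-(propan-2-yl)-1,2,3,3a,4,5,8,8a-octahydroazulen-4-yl 4-hydroxybenzoate (CNP0273650.13) | C/C=C(\C)C(=O)O[C@H]1C=C(C)C[C@@H](OC(=O)c2ccc(O)cc2)[C@@H]2[C@@]1(C)CC[C@@]2(O)C(C)C | target

Total step count: 15. Longest linear sequence: 14 steps (steps 1–10 and 12–15; step 11 prepares acid 22).

**Steps most likely to fail**

Step 8. The photoaddition may lose regiocontrol (partial head-to-tail orientation of allene), or the β,γ-unsaturated ketones of the product may undergo secondary photoreaction (1,3-acyl shift) as they accumulate. The fallback sets out from 13 and returns at 16. Acetylation (Ac2O, pyridine, 0 °C) would give the enol acetate of 13 F2, formed together with its regioisomer at the other carbonyl, which behaves identically. Irradiation through Pyrex (λ > 300 nm) with allene, the enol-ester version of the de Mayo reaction, would give the isolable acetoxy cyclobutane photoadduct F3, from which any head-to-tail isomer can be removed. K2CO3 in MeOH would then cleave the acetate, and the free cyclobutanol would fragment by retro-aldol reaction to 16.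

Step 4. The aluminium enolate may be protonated on work-up without closing ring A, or may close it with low diastereoselectivity at C4. The fallback sets out from 7 and returns at 9. The same copper-catalysed conjugate methylation would be run with silylation of the enolate in the flask (TMSOTf, then Et3N) to give the regiodefined silyl enol ether 3-methyl-3-(4-methyl-3-oxopentyl)-1-(trimethylsilyloxy)cyclopent-1-ene F1. TiCl4 in CH2Cl2 at −78 °C would then bring about an intramolecular Mukaiyama aldol addition to the side-chain ketone through the titanium chelate of the two oxygens, giving 9.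

Step 13. Facial selectivity of hydride delivery to C10 in the flexible seven-membered ring may be poor or reversed (attack from the concave face). The fallback sets out from 23 and returns at 26, replacing step 14. The reduction product would then be the C10 epimer of 24 F4, which would be esterified with inversion at C10 by a Mitsunobu reaction with (E)-2-methylbut-2-enoic acid (tiglic acid), PPh3 and DIAD in toluene, giving 26 directly.

**Further compounds**
F1 | step 4 | 3-methyl-3-(4-methyl-3-oxopentyl)-1-(trimethylsilyloxy)cyclopent-1-ene (quaternary centre as in 9) | C[Si](C)(C)OC1=C[C@@](C)(CCC(=O)C(C)C)CC1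
F2 | step 8 | enol acetate of 13 (acetyl on the C6 oxygen) | O=C1C=C(OC(C)=O)[C@@H]2[C@@]1(C)CC[C@@]2(O)C(C)C
F3 | step 8 | acetoxy cyclobutane photoadduct of F2 and allene (mixture at the cyclobutane carbons) | O=C1C2C(=C)CC2(OC(C)=O)[C@@H]3[C@@]1(C)CC[C@@]3(O)C(C)C
F4 | step 13 | C10 epimer of 24 (8R in azulene numbering) | O[C@@H]1C=C(C)C[C@@H](OC(=O)c2ccc(O[Si](C)(C)C(C)(C)C)cc2)[C@@H]3[C@@]1(C)CC[C@@]3(O)C(C)C
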